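The earlier runs and the new flask are calculated with made-up constants.

In fractions of the X charged per minute, solid X falls 0.00714 min⁻¹ in the summer run and 0.00610 min⁻¹ in the noon run, though noon holds 2.31 times the charge. Both carry the same equivalents of E, so noon starts with that same factor in [E], and its loss in M per minute reads 1.97 times the summer loss, as it should if dissolved X stands at one level. I take the mean pace, 0.00662 min⁻¹.

| setting | summer | noon | flask |
|---|---|---|---|
| X | 0.013 M | 0.030 M | 0.020 M |
| E | 0.95 equiv | 0.95 equiv | 0.950 equiv |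
| remark | run made earlier | run made earlier |  |
| time |  |  | 20 min |

- summer (time / min: X / %, Z / %): 1.50: 93.4, 1.5; 3.00: 91.4, 0.8; 5.00: 89.2, 0; 6.00: 92.1, 0.4; 8.00: 88.4, 1.8; 10.0: 87.0, 0.8; 12.0: 85.9, 0.1
- noon (time / min: X / %, Z / %): 1.50: 95.7, 0.7; 3.00: 96.8, 0; 5.00: 93.8, 0; 6.00: 93.1, 1.7; 8.00: 90.6, 0; 10.0: 89.8, 1.6; 12.0: 89.3, 0

(readings scatter by 1 percentage point)

- X at 20 min, in percent of the X charged (only what is still solid)
- Z at 20 min, in percent of the X charged
- D at 20 min, in percent of the X charged
- G at 20 min, in percent of the X charged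

- as a solid, counted per litre of solution: X
- at the start none of X is in solution

What is that level? By 1.50 min the summer run has lost 6.6 percentage points, more than the 0.99 points the pace gives, so a quick first step comes before the slow fall. The gap to the line, times the charge, gives 7.29 × 10⁻⁴ M in the summer run and 9.92 × 10⁻⁴ M in the noon run. Their mean I read as the dissolved level, the solubility 8.61 × 10⁻⁴ M, a reading with a scatter of 1 point behind it.

What does this leave in the new flask? At 0.020 M, S takes 4.30 % of the charge and the pace takes 13.2 % by 20 min, so I commit to 82.5 % solid. D and G were not read in either run, so I put no number of my own on them.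

The forecast gives a little more solid than I do, 84 %, with Z 0.7 %, D 3 % and G 7 %, and holds that “dissolved X stays saturated and reaction with E limits consumption”.

The flask gives X 81.7 %, Z 0.418 %, D 3.79 % and G 6.31 %, each inside the forecast's range.

    Q + E → Z + L (k = 0.100 L mol⁻¹ s⁻¹)
    Q + E → D + L (k = 0.0950 L mol⁻¹ s⁻¹)
    E + Z → G + L (k = 0.360 L mol⁻¹ s⁻¹)
    E + D → G + L (k = 0.0710 L mol⁻¹ s⁻¹)
    X ⇌ Q, rate k5*(cs5 - [Q]) while solid is left; crystals form when [Q] > cs5 (solubility = 0.790 mM, k = 0.0550 s⁻¹)
    Z → J (k = 0.00810 s⁻¹)

In this flask dissolved X, Q, stands at 3.70 % at 2.00 min and 3.75 % at 20.0 min, and S over this charge gives 4.30 %. In one more flask with 0.0050 M of X, S takes 17.2 % of the charge, and with the same pace that leaves 69.6 % solid. That flask holds Q 15.6 % and solid X 69.0 % at 20.0 min.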